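**Retrosynthetic overview**

- Alopecurone G comes from its ring B silyl ether by fluoride; ring A is the last ring made.
- Ring A is disconnected at C8–C8a and C4a–C5: a [4+2] addition of a lavandulyl-bearing 1-methoxy-3-silyloxydiene to the C4a=C8a bond of an (S)-2-aryl-5-sulfinyl-2,3-dihydropyran-4-one, then loss of methanol and benzenesulfenic acid. The feature used is the row O7–C7, lavandulyl–C8, O1–C8a on ring A, with the C8a–C4a bond shared with ring C.
- The dienophile comes from ring C formation by a catalytic asymmetric hetero-Diels–Alder reaction of the ring B aldehyde (sets C2), then C5 iodination, C–S coupling and S-oxidation.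
- The diene comes from (S)-limonene, whose C4 becomes the lavandulyl stereocentre: ring cleavage, isopropylidene Wittig on the aldehyde arm, then formylation, O-methylation and silylation on the methyl ketone arm.
- Ring order: ring B bought, ring C (step 8), ring A (step 12).

Key step: step 12

Assumption: the (S)-BINOL titanium catalyst is taken to deliver the diene to the Si face of the aryl aldehyde, as this catalyst type does in aryl aldehyde allylation, giving the (S)-pyranone; if the sense is opposite, (R)-BINOL is used with no other change.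

Remark: the stereocentre taken from limonene is never touched; its descriptor changes from S (limonene and the open-chain ketones) to R (diene and flavanones) only because the CIP priorities of its neighbours change.

**Route**

Step 1
Reactants: 1 (S)-(−)-limonene
Product: 2 (4S)-limonene 1,2-oxide (both epoxide diastereomers)
Conditions: mCPBA (1.0 equiv), CH2Cl2, 0 °C
Reagents that add atoms: mCPBA, O=C(OO)c1cccc(Cl)c1
Why: Prilezhaev epoxidation should pick the more electron-rich trisubstituted ring alkene over the isopropenyl group, and both epoxide diastereomers converge in step 2.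

Step 2
Reactants: 2 (4S)-limonene 1,2-oxide
Product: 4 (3S)-6-oxo-3-(prop-1-en-2-yl)heptanal, via limonene-1,2-diol 3 (not isolated)
Conditions: H5IO6, THF–H2O, 0 °C to rt
Reagents that add atoms: water, O
Why: Periodic acid should hydrolyse the epoxide and cleave the resulting diol (Malaprade glycol cleavage) in one pot, turning C1 into the methyl ketone and C2 into the aldehyde while the stereocentre, β to the aldehyde, cannot epimerise.

Step 3
Reactants: 4 (3S)-6-oxo-3-(prop-1-en-2-yl)heptanal
Product: 5 (5S)-8-methyl-5-(prop-1-en-2-yl)non-7-en-2-one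
Conditions: iPrPPh3I, n-BuLi, THF, 0 °C; ylide added to 4, −78 to 0 °C
Reagents that add atoms: isopropyltriphenylphosphonium iodide, CC(C)[P+](c1ccccc1)(c1ccccc1)c1ccccc1.[I-]
Why: Wittig olefination with a non-stabilised ylide is much faster at an aldehyde than at a methyl ketone, and adding one equivalent of ylide to the cold keto aldehyde should limit enolisation and intramolecular aldol reaction while building the prenyl arm.

Step 4
Reactants: 5 (5S)-8-methyl-5-(prop-1-en-2-yl)non-7-en-2-one
Product: 7 (1Z,6S)-1-hydroxy-9-methyl-6-(prop-1-en-2-yl)deca-1,8-dien-3-one (enol form of the 3-oxo aldehyde), via kinetic lithium enolate 6 (not isolated)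
Conditions: LiN(iPr)2, THF, −78 °C; HCO2CH2CF3, −78 °C; 1 M HCl
Reagents that add atoms: 2,2,2-trifluoroethyl formate, O=COCC(F)(F)F
Why: Kinetic deprotonation should occur at the unhindered methyl group and the enolate is C-formylated by the activated formate (crossed Claisen condensation).

Step 5
Reactants: 7 (1Z,6S)-1-hydroxy-9-methyl-6-(prop-1-en-2-yl)deca-1,8-dien-3-one
Product: 8 (1E,6S)-1-methoxy-9-methyl-6-(prop-1-en-2-yl)deca-1,8-dien-3-one
Conditions: Me2SO4, K2CO3, acetone, rt
Reagents that add atoms: dimethyl sulfate, COS(=O)(=O)OC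
Why: O-alkylation of a hydroxymethylene ketone enolate with a hard methylating agent should occur at the formyl oxygen, and any Z enol ether should equilibrate to the more stable E isomer.

Step 6
Reactants: 8 (1E,6S)-1-methoxy-9-methyl-6-(prop-1-en-2-yl)deca-1,8-dien-3-one
Product: 9 (1E,3Z,6R)-1-methoxy-9-methyl-6-(prop-1-en-2-yl)-3-(trimethylsilyloxy)deca-1,3,8-triene, that is (1E,3Z)-1-methoxy-3-(trimethylsilyloxy)-4-[(2R)-lavandulyl]buta-1,3-diene
Conditions: TMSOTf, Et3N, Et2O, 0 °C
Reagents that add atoms: trimethylsilyl trifluoromethanesulfonate, C[Si](C)(C)OS(=O)(=O)C(F)(F)F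
Why: Silyl enol ether formation at the only enolisable α-CH2 gives the 1-methoxy-3-silyloxydiene, and the 3Z isomer, with the alkyl group outside in the s-cis form, is expected as for simpler 4-alkyl analogues.

Step 7
Reactants: 10 4-hydroxy-2-methoxybenzaldehyde
Product: 11 4-(tert-butyldimethylsilyloxy)-2-methoxybenzaldehyde
Conditions: TBSCl, imidazole, DMF, rt
Reagents that add atoms: tert-butyldimethylsilyl chloride, CC(C)(C)[Si](C)(C)Cl
Why: Standard phenol silylation, with a silyl ether chosen so that the final unmasking uses fluoride and not acid, which could add O7 to the isopropenyl group or ionise the C2–O1 bond.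

Step 8
Reactants: 11 4-(tert-butyldimethylsilyloxy)-2-methoxybenzaldehyde, 12 (E)-1-methoxy-3-(trimethylsilyloxy)buta-1,3-diene
Product: 14 (2S)-2-[4-(tert-butyldimethylsilyloxy)-2-methoxyphenyl]-2,3-dihydro-4H-pyran-4-one, via Mukaiyama aldol silyl ether 13 (not isolated)
Conditions: (S)-BINOL (20 mol%), Ti(OiPr)4 (10 mol%), 4 Å MS, Et2O, −20 °C; then TFA, CH2Cl2, 0 °C
Reagents that add atoms: none
Why: Titanium–BINOL catalysed hetero-Diels–Alder reaction, which runs by Mukaiyama aldol addition to the Si face of the aldehyde and acid-induced ring closure with loss of methanol, so that C2 is set by the chiral catalyst.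

Step 9
Reactants: 14 (2S)-2-[4-(tert-butyldimethylsilyloxy)-2-methoxyphenyl]-2,3-dihydro-4H-pyran-4-one
Product: 15 (2S)-2-[4-(tert-butyldimethylsilyloxy)-2-methoxyphenyl]-5-iodo-2,3-dihydro-4H-pyran-4-one
Conditions: I2, pyridine–CH2Cl2, 0 °C to rt
Reagents that add atoms: iodine, II
Why: Pyridine-mediated α-iodination of an enone, a known reaction of 2,3-dihydropyran-4-ones, should functionalise C5 only, since this mild reagent does not iodinate the dialkoxyarene and C2 is not involved.

Step 10
Reactants: 15 (2S)-2-[4-(tert-butyldimethylsilyloxy)-2-methoxyphenyl]-5-iodo-2,3-dihydro-4H-pyran-4-one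
Product: 16 (2S)-2-[4-(tert-butyldimethylsilyloxy)-2-methoxyphenyl]-5-(phenylthio)-2,3-dihydro-4H-pyran-4-one
Conditions: PhSH, Pd2(dba)3 (2.5 mol%), Xantphos (5 mol%), iPr2NEt, 1,4-dioxane, 80 °C
Reagents that add atoms: thiophenol, Sc1ccccc1
Why: Palladium-catalysed C–S cross-coupling of an α-iodoenone with a thiol under a hindered amine base should install sulfur at C5 without any electrophilic sulfur reagent that could attack ring B.

Step 11
Reactants: 16 (2S)-2-[4-(tert-butyldimethylsilyloxy)-2-methoxyphenyl]-5-(phenylthio)-2,3-dihydro-4H-pyran-4-one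
Product: 17 (2S)-2-[4-(tert-butyldimethylsilyloxy)-2-methoxyphenyl]-5-(phenylsulfinyl)-2,3-dihydro-4H-pyran-4-one (both sulfur epimers)
Conditions: mCPBA (1.0 equiv), CH2Cl2, −78 to −40 °C
Reagents that add atoms: mCPBA, O=C(OO)c1cccc(Cl)c1
Why: Sulfide to sulfoxide oxidation with one equivalent of peracid at low temperature should stop before the sulfone and spare the push–pull alkene, and both sulfur epimers serve because sulfur is lost in step 12.

Step 12
Reactants: 17 (2S)-2-[4-(tert-butyldimethylsilyloxy)-2-methoxyphenyl]-5-(phenylsulfinyl)-2,3-dihydro-4H-pyran-4-one, 9 (1E,3Z)-1-methoxy-3-(trimethylsilyloxy)-4-[(2R)-lavandulyl]buta-1,3-diene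
Product: 21 alopecurone G 4'-O-TBS ether, (2S)-2-[4-(tert-butyldimethylsilyloxy)-2-methoxyphenyl]-7-hydroxy-8-[(2R)-5-methyl-2-(prop-1-en-2-yl)hex-4-en-1-yl]chroman-4-one, via silyl enol ether cycloadduct 18 (not isolated), via enone sulfoxide 19 (not isolated), via dienone tautomer 20 (not isolated)
Conditions: ZnBr2 (1.2 equiv), 9 (2 equiv), CH2Cl2, −30 to 0 °C; 0.1 M HCl–THF, 0 °C; then toluene, 70 °C
Reagents that add atoms: none
Why: ZnBr2 chelates the sulfinyl and C4 carbonyl oxygens of 17 and the silyloxydiene adds across C4a=C8a in a normal-demand [4+2] cycloaddition (concerted but asynchronous, its Mukaiyama–Michael limit leading to the same adduct), the closest known reaction type being the Diels–Alder addition of 1-alkoxy-3-silyloxydienes to 3-sulfinylchromones and other α-sulfinyl enones with aromatising loss of sulfenic acid and alcohol. Ring A is closed by this intermolecular [4+2] cycloaddition, which forms C8–C8a and C4a–C5 on one face of the dienophile and so gives the cis-fused adduct 18 with H8a syn to the sulfinyl group. Dilute acid at 0 °C then hydrolyses the silyl enol ether and expels the β-methoxy group to give enone 19 before any sulfoxide pyrolysis, so that on warming only H8a is left for the syn elimination of benzenesulfenic acid, and dienone 20 tautomerises to the C7 phenol. No new stereocentre survives, because C4a, C5, C8 and C8a all end as sp2 carbons, and the C2 and lavandulyl centres are spectators that meet no base. The selectivity the step needs is regiochemical, and it is secured by matching the largest donor coefficient of the diene at its alkyl-bearing terminus with the acceptor β carbon C8a, an orientation that the carbonyl and the sulfinyl group on C4a both reinforce and that places the lavandulyl group between O7 and O1. The direction of sulfenic acid loss, which would otherwise risk opening ring C, is secured by the order of the two eliminations.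

Step 13
Reactants: 21 alopecurone G 4'-O-TBS ether
Product: 22 alopecurone G, (2S)-7-hydroxy-2-(4-hydroxy-2-methoxyphenyl)-8-[(2R)-5-methyl-2-(prop-1-en-2-yl)hex-4-en-1-yl]chroman-4-one
Conditions: KHF2, MeOH, rt
Reagents that add atoms: none
Why: Fluoride cleavage of a phenolic silyl ether under near-neutral conditions should free the 4'-hydroxyl without acid-induced cyclisation of O7 onto the isopropenyl group and without base-induced opening of the flavanone at C2.

**Compound list**

1 | (S)-(−)-limonene, (4S)-1-methyl-4-(prop-1-en-2-yl)cyclohex-1-ene | CC1=CC[C@H](CC1)C(C)=C | starting material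
2 | (4S)-limonene 1,2-oxide, both epoxide diastereomers | CC12OC1C[C@H](CC2)C(C)=C | intermediate
3 | (4S)-1-methyl-4-(prop-1-en-2-yl)cyclohexane-1,2-diol | CC1(O)C(O)C[C@H](CC1)C(C)=C | intermediate (not isolated)
4 | (3S)-6-oxo-3-(prop-1-en-2-yl)heptanal | O=CC[C@H](CCC(C)=O)C(C)=C | intermediate
5 | (5S)-8-methyl-5-(prop-1-en-2-yl)non-7-en-2-one | C=C(C)[C@H](CC=C(C)C)CCC(C)=O | intermediate
6 | lithium (5S)-8-methyl-5-(prop-1-en-2-yl)nona-1,7-dien-2-olate | C=C(C)[C@H](CC=C(C)C)CCC(=C)O[Li] | intermediate (not isolated)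
7 | (1Z,6S)-1-hydroxy-9-methyl-6-(prop-1-en-2-yl)deca-1,8-dien-3-one | C=C(C)[C@H](CC=C(C)C)CCC(=O)/C=C\O | intermediate
8 | (1E,6S)-1-methoxy-9-methyl-6-(prop-1-en-2-yl)deca-1,8-dien-3-one | C=C(C)[C@H](CC=C(C)C)CCC(=O)/C=C/OC | intermediate
9 | (1E,3Z,6R)-1-methoxy-9-methyl-6-(prop-1-en-2-yl)-3-(trimethylsilyloxy)deca-1,3,8-triene | C=C(C)[C@H](CC=C(C)C)C/C=C(O[Si](C)(C)C)/C=C/OC | intermediate
10 | 4-hydroxy-2-methoxybenzaldehyde | COc1cc(O)ccc1C=O | starting material
11 | 4-(tert-butyldimethylsilyloxy)-2-methoxybenzaldehyde | COc1cc(O[Si](C)(C)C(C)(C)C)ccc1C=O | intermediate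
12 | (E)-1-methoxy-3-(trimethylsilyloxy)buta-1,3-diene | CO/C=C/C(=C)O[Si](C)(C)C | starting material
13 | (1E,5S)-5-[4-(tert-butyldimethylsilyloxy)-2-methoxyphenyl]-1-methoxy-5-(trimethylsilyloxy)pent-1-en-3-one | CO/C=C/C(=O)C[C@H](O[Si](C)(C)C)c1ccc(O[Si](C)(C)C(C)(C)C)cc1OC | intermediate (not isolated)
14 | (2S)-2-[4-(tert-butyldimethylsilyloxy)-2-methoxyphenyl]-2,3-dihydro-4H-pyran-4-one | O=C1C[C@@H](c2ccc(O[Si](C)(C)C(C)(C)C)cc2OC)OC=C1 | intermediate
15 | (2S)-2-[4-(tert-butyldimethylsilyloxy)-2-methoxyphenyl]-5-iodo-2,3-dihydro-4H-pyran-4-one | O=C1C[C@@H](c2ccc(O[Si](C)(C)C(C)(C)C)cc2OC)OC=C1I | intermediate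
16 | (2S)-2-[4-(tert-butyldimethylsilyloxy)-2-methoxyphenyl]-5-(phenylthio)-2,3-dihydro-4H-pyran-4-one | O=C1C[C@@H](c2ccc(O[Si](C)(C)C(C)(C)C)cc2OC)OC=C1Sc1ccccc1 | intermediate
17 | (2S)-2-[4-(tert-butyldimethylsilyloxy)-2-methoxyphenyl]-5-(phenylsulfinyl)-2,3-dihydro-4H-pyran-4-one, both sulfur epimers | O=C1C[C@@H](c2ccc(O[Si](C)(C)C(C)(C)C)cc2OC)OC=C1S(=O)c1ccccc1 | intermediate
18 | cis-fused cycloadduct: (2S)-2-aryl-5-methoxy-4a-(phenylsulfinyl)-7-(trimethylsilyloxy)-8-[(2R)-lavandulyl]-4a,5,8,8a-tetrahydrochroman-4-one, mixture at C4a, C5, C8, C8a and sulfur | C=C(C)[C@H](CC=C(C)C)CC1C(O[Si](C)(C)C)=CC(OC)C2(S(=O)c3ccccc3)C(=O)C[C@@H](c3ccc(O[Si](C)(C)C(C)(C)C)cc3OC)OC12 | intermediate (not isolated)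
19 | enone sulfoxide: (2S)-2-aryl-4a-(phenylsulfinyl)-8-[(2R)-lavandulyl]-2,3,8,8a-tetrahydro-4aH-chromene-4,7-dione with C5=C6 | C=C(C)[C@H](CC=C(C)C)CC1C(=O)C=CC2(S(=O)c3ccccc3)C(=O)C[C@@H](c3ccc(O[Si](C)(C)C(C)(C)C)cc3OC)OC12 | intermediate (not isolated)
20 | dienone tautomer of 21: (2S)-2-aryl-8-[(2R)-lavandulyl]-2,3-dihydro-8H-chromene-4,7-dione with C4a=C8a and C5=C6 | C=C(C)[C@H](CC=C(C)C)CC1C(=O)C=CC2=C1O[C@H](c1ccc(O[Si](C)(C)C(C)(C)C)cc1OC)CC2=O | intermediate (not isolated)
21 | alopecurone G 4'-O-TBS ether | C=C(C)[C@H](CC=C(C)C)Cc1c(O)ccc2c1O[C@H](c1ccc(O[Si](C)(C)C(C)(C)C)cc1OC)CC2=O | intermediate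
22 | alopecurone G | C=C(C)[C@H](CC=C(C)C)Cc1c(O)ccc2c1O[C@H](c1ccc(O)cc1OC)CC2=O | target

**Count and risks**

Total step count: 13. Longest linear sequence: 8 steps (steps 1 to 6, then 12 and 13).

Step 12. The push–pull C4a=C8a bond is a sluggish acceptor, so the zinc halide may consume the silyloxydiene by protodesilylation before C–C bond formation, and long contact with the Lewis acid could ionise the benzylic C2–O1 bond and erode the C2 configuration. The fallback sets out from hydroxymethylene ketone 7 and comes back to the route at enone sulfoxide 19. Condensation of 7 with dimethylamine (THF, rt) should give the enaminone (1E,6S)-1-(dimethylamino)-9-methyl-6-(prop-1-en-2-yl)deca-1,8-dien-3-one F1. Deprotonation and silylation (KN(SiMe3)2, TBSCl, THF, −78 °C) should give the 1-amino-3-silyloxydiene (1E,3Z)-1-(dimethylamino)-3-(tert-butyldimethylsilyloxy)-4-[(2R)-lavandulyl]buta-1,3-diene F2. This far more electron-rich diene should add to 17 in toluene at room temperature with no Lewis acid, giving the amino cycloadduct F3. Dilute HCl in THF at 0 °C should then hydrolyse the silyl enol ether and expel dimethylamine to give 19, which is warmed as in step 12 to give 21.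

Step 8. The electron-rich, ortho-substituted aldehyde may turn over slowly and with poor facial selectivity, and the acid used for ring closure may ionise the doubly donor-substituted benzylic carbinol and lower the enantiomeric purity. The fallback sets out from aldehyde 11 and comes back at pyranone 14. Allylation with (−)-Ipc2B(allyl) (Et2O, −78 °C; NaOH, H2O2), which delivers allyl to the Si face of aryl aldehydes, should give (1S)-1-[4-(tert-butyldimethylsilyloxy)-2-methoxyphenyl]but-3-en-1-ol F4. Silylation (Et3SiCl, imidazole) should give its triethylsilyl ether F5. Tsuji–Wacker oxidation (PdCl2, Cu(OAc)2, O2, DMA–H2O) should give (4S)-4-[4-(tert-butyldimethylsilyloxy)-2-methoxyphenyl]-4-(triethylsilyloxy)butan-2-one F6. Formylation of its kinetic methyl enolate as in step 4 should give the hydroxymethylene ketone (1Z,5S)-5-[4-(tert-butyldimethylsilyloxy)-2-methoxyphenyl]-1-hydroxy-5-(triethylsilyloxy)pent-1-en-3-one F7. Mild aqueous acid (AcOH–THF–H2O, rt) should remove the triethylsilyl group and cyclodehydrate the resulting hydroxy keto aldehyde to 14.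

Step 10. Thiolate may bind and deactivate palladium or reduce the C–I bond back to C–H, and prolonged heating with amine may open the pyranone by β-elimination. The fallback sets out from pyranone 14 and comes back at sulfide 16, bypassing iodide 15. It is a direct electrophilic sulfenylation of the enol ether carbon C5 with PhSCl (1.0 equiv, pyridine, CH2Cl2, −78 °C), by addition and loss of HCl, accepting some risk of attack on ring B. It makes no new compound (F0).

**Further compounds**

F1 | step 12 | (1E,6S)-1-(dimethylamino)-9-methyl-6-(prop-1-en-2-yl)deca-1,8-dien-3-one | C=C(C)[C@H](CC=C(C)C)CCC(=O)/C=C/N(C)C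
F2 | step 12 | (1E,3Z)-1-(dimethylamino)-3-(tert-butyldimethylsilyloxy)-4-[(2R)-lavandulyl]buta-1,3-diene | C=C(C)[C@H](CC=C(C)C)C/C=C(O[Si](C)(C)C(C)(C)C)/C=C/N(C)C
F3 | step 12 | cis-fused amino cycloadduct: (2S)-2-aryl-5-(dimethylamino)-4a-(phenylsulfinyl)-7-(tert-butyldimethylsilyloxy)-8-[(2R)-lavandulyl]-4a,5,8,8a-tetrahydrochroman-4-one | C=C(C)[C@H](CC=C(C)C)CC1C(O[Si](C)(C)C(C)(C)C)=CC(N(C)C)C2(S(=O)c3ccccc3)C(=O)C[C@@H](c3ccc(O[Si](C)(C)C(C)(C)C)cc3OC)OC12
F4 | step 8 | (1S)-1-[4-(tert-butyldimethylsilyloxy)-2-methoxyphenyl]but-3-en-1-ol | C=CC[C@H](O)c1ccc(O[Si](C)(C)C(C)(C)C)cc1OC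
F5 | step 8 | (1S)-1-[4-(tert-butyldimethylsilyloxy)-2-methoxyphenyl]-1-(triethylsilyloxy)but-3-ene | C=CC[C@H](O[Si](CC)(CC)CC)c1ccc(O[Si](C)(C)C(C)(C)C)cc1OC
F6 | step 8 | (4S)-4-[4-(tert-butyldimethylsilyloxy)-2-methoxyphenyl]-4-(triethylsilyloxy)butan-2-one | CC(=O)C[C@H](O[Si](CC)(CC)CC)c1ccc(O[Si](C)(C)C(C)(C)C)cc1OC
F7 | step 8 | (1Z,5S)-5-[4-(tert-butyldimethylsilyloxy)-2-methoxyphenyl]-1-hydroxy-5-(triethylsilyloxy)pent-1-en-3-one | O/C=C\C(=O)C[C@H](O[Si](CC)(CC)CC)c1ccc(O[Si](C)(C)C(C)(C)C)cc1OC
F0 | step 10 | none | none
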